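The 2,3-dihydro-4H-pyran-4-one ring is disconnected at C2–C3 and C4–C5. This exploits two features: O1–C6(CH3)=C5 is an enol ether whose C5 is a natural acyl acceptor, and the lone stereocentre C2 sits one CH2 (C3) away from the C4 carbonyl, i.e. the ring holds a homologated α-alkoxy acid. The precursor is an acyclic (R)-α-(isopropenyloxy) diazomethyl ketone made from methyl (R)-glycidate. On photolysis, Wolff rearrangement shifts C2 onto the diazo carbon with retention (C2–C3), and the ketene formed C-acylates the tethered enol ether (C4–C5), closing the ring and giving the target in the last step.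

Key step: step 6

Remark: ring atoms are numbered O1, C2 (stereocentre), C3 (CH2), C4 (C=O), C5 (=CH), C6 (C–CH3). Erucyl alcohol, methyl (R)-glycidate, 2-methoxypropene and trimethylsilyldiazomethane solution are taken as catalogue materials.

Step 1
Reactants: 1 erucyl alcohol [(13Z)-docos-13-en-1-ol]
Product: 2 erucyl bromide [(13Z)-1-bromodocos-13-ene]
Conditions: CBr4, PPh3, CH2Cl2, 0 °C to rt
Reagents that add atoms: carbon tetrabromide BrC(Br)(Br)Br
Why: Appel reaction: the alkoxyphosphonium ion is displaced by bromide in an SN2 step at the primary carbon under neutral conditions that leave the Z alkene untouched.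

Step 2
Reactants: 2 erucyl bromide; 3 methyl (R)-glycidate
Product: 5 methyl (2R,16Z)-2-hydroxypentacos-16-enoate, via (13Z)-docos-13-enylmagnesium bromide 4 (not isolated)
Conditions: Mg, THF, 45 °C; then added slowly to 3 (1.3 equiv) and CuBr·SMe2 (10 mol %), THF, –78 to –40 °C; then H2O
Reagents that add atoms: magnesium [Mg] (held only in intermediate 4)
Why: Grignard formation, then copper-catalysed SN2 opening of the epoxide at its unsubstituted CH2 (organocuprate epoxide opening), which should outpace addition to the ester at low temperature; the C–O bond at the glycidate stereocentre is not broken, so its R configuration passes unchanged into the α-hydroxy ester.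

Step 3
Reactants: 5 methyl (2R,16Z)-2-hydroxypentacos-16-enoate; 6 2-methoxypropene
Product: 8 methyl (2R,16Z)-2-(prop-1-en-2-yloxy)pentacos-16-enoate, via mixed methyl ketal 7 (not isolated)
Conditions: 6 (3 equiv), PPTS (2 mol %), CH2Cl2, 0 °C; then iPr2NEt (2.5 equiv), TMSOTf (1.3 equiv), –20 to 0 °C; aq NaHCO3
Reagents that add atoms: 2-methoxypropene COC(C)=C (reactant 6)
Why: Acid-catalysed ketalisation followed by silyl triflate/amine elimination of methanol (ketal-to-enol-ether elimination): the more basic methoxy oxygen should be silylated and leave, and the oxocarbenium ion is deprotonated to the isopropenyl ether without touching the stereocentre.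

Step 4
Reactants: 8 methyl (2R,16Z)-2-(prop-1-en-2-yloxy)pentacos-16-enoate
Product: 9 potassium (2R,16Z)-2-(prop-1-en-2-yloxy)pentacos-16-enoate
Conditions: KOSiMe3 (1.05 equiv), THF, rt; evaporation, trituration with dry Et2O
Reagents that add atoms: potassium trimethylsilanolate C[Si](C)(C)[O-].[K+]
Why: Anhydrous silanolate cleavage of the methyl ester gives the carboxylate salt directly, so the acid-labile enol ether never meets a free carboxylic acid, and the weakly basic reagent should not epimerise the α-alkoxy centre.

Step 5
Reactants: 9 potassium (2R,16Z)-2-(prop-1-en-2-yloxy)pentacos-16-enoate; 10 trimethylsilyldiazomethane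
Product: 12 (3R,17Z)-1-diazo-3-(prop-1-en-2-yloxy)hexacos-17-en-2-one, via mixed carbonic anhydride 11 (not isolated)
Conditions: iBuOCOCl (1.1 equiv), N-methylmorpholine (5 mol %), THF, –15 °C; then 10 (2 equiv, hexanes), MeCN, 0 °C to rt; aq NaHCO3; Et3N-deactivated silica
Reagents that add atoms: trimethylsilyldiazomethane C[Si](C)(C)C=[N+]=[N-] (reactant 10); isobutyl chloroformate CC(C)COC(=O)Cl (held only in intermediate 11)
Why: Mixed-anhydride activation followed by C-acylation of the diazoalkane (diazoketone synthesis, first stage of the Arndt–Eistert homologation) under neutral conditions, the carbonate leaving group taking up the silyl group; the stereocentre next to the acyl group is not deprotonated.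

Step 6
Reactants: 12 (3R,17Z)-1-diazo-3-(prop-1-en-2-yloxy)hexacos-17-en-2-one
Product: 14 (2R)-6-methyl-2-[(14Z)-tricos-14-en-1-yl]-2,3-dihydro-4H-pyran-4-one (target), via ketene 13 (not isolated)
Conditions: hν (365 nm), dry degassed MeCN (0.005 M), rt
Reagents that add atoms: none
Why: Proposed new method: direct irradiation expels N2 from the s-Z diazoketone with concerted 1,2-shift of the alkoxy-bearing carbon from the carbonyl carbon to the diazo carbon (Wolff rearrangement, new C2–C3 bond, the former acyl carbon becoming the ketene carbon C4), and the enol ether terminus C5 then adds to C4 of ketene 13 (new C4–C5 bond) to give an oxocarbenium enolate that tautomerises to the vinylogous ester. The closest known reaction types are the Arndt–Eistert homologation of alpha-alkoxy acids with capture of the ketene by a nucleophile and the C-acylation of enol ethers by ketenes and acyl chlorides to beta-alkoxy enones; their merger in one ring-forming event is the untested part. The pyranone ring closes by a 6-(enolendo)-exo-dig attack of C5 on the sp carbon in the plane of the ketene C=O pi* orbital, a plane that already contains C2, whereas the alternative [2+2] collapse would demand a 2-oxabicyclo[2.2.0]hexanone and is ruled out by strain. No stereocentre is created: C2 migrates with retention, so the R centre of the glycidate becomes C2 of the ring. The step needs rearrangement to outrun carbene addition to the enol ether, and ring closure to outrun ketene dimerisation and C2–O1 cleavage of the zwitterion; metal-free photolysis, high dilution, a dry aprotic medium and the short tether are meant to secure this.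

Compound list
1 | erucyl alcohol, (13Z)-docos-13-en-1-ol | CCCCCCCC/C=C\CCCCCCCCCCCCO | starting material
2 | erucyl bromide, (13Z)-1-bromodocos-13-ene | CCCCCCCC/C=C\CCCCCCCCCCCCBr | intermediate
3 | methyl (R)-glycidate, methyl (2R)-oxirane-2-carboxylate | COC(=O)[C@H]1CO1 | starting material
4 | (13Z)-docos-13-enylmagnesium bromide | CCCCCCCC/C=C\CCCCCCCCCCCC[Mg]Br | intermediate (not isolated)
5 | methyl (2R,16Z)-2-hydroxypentacos-16-enoate | CCCCCCCC/C=C\CCCCCCCCCCCCC[C@@H](O)C(=O)OC | intermediate
6 | 2-methoxypropene | COC(C)=C | starting material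
7 | methyl (2R,16Z)-2-[(2-methoxypropan-2-yl)oxy]pentacos-16-enoate (mixed methyl ketal) | CCCCCCCC/C=C\CCCCCCCCCCCCC[C@@H](OC(C)(C)OC)C(=O)OC | intermediate (not isolated)
8 | methyl (2R,16Z)-2-(prop-1-en-2-yloxy)pentacos-16-enoate | CCCCCCCC/C=C\CCCCCCCCCCCCC[C@@H](OC(C)=C)C(=O)OC | intermediate
9 | potassium (2R,16Z)-2-(prop-1-en-2-yloxy)pentacos-16-enoate | CCCCCCCC/C=C\CCCCCCCCCCCCC[C@@H](OC(C)=C)C(=O)[O-].[K+] | intermediate
10 | trimethylsilyldiazomethane | C[Si](C)(C)C=[N+]=[N-] | starting material
11 | isobutyl carbonic (2R,16Z)-2-(prop-1-en-2-yloxy)pentacos-16-enoic anhydride (mixed carbonic anhydride) | CCCCCCCC/C=C\CCCCCCCCCCCCC[C@@H](OC(C)=C)C(=O)OC(=O)OCC(C)C | intermediate (not isolated)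
12 | (3R,17Z)-1-diazo-3-(prop-1-en-2-yloxy)hexacos-17-en-2-one | CCCCCCCC/C=C\CCCCCCCCCCCCC[C@@H](OC(C)=C)C(=O)C=[N+]=[N-] | intermediate
13 | (3R,17Z)-3-(prop-1-en-2-yloxy)hexacosa-1,17-dien-1-one (ketene) | CCCCCCCC/C=C\CCCCCCCCCCCCC[C@@H](OC(C)=C)C=C=O | intermediate (not isolated)
14 | (2R)-6-methyl-2-[(14Z)-tricos-14-en-1-yl]-2,3-dihydro-4H-pyran-4-one | CCCCCCCC/C=C\CCCCCCCCCCCCC[C@@H]1CC(=O)C=C(C)O1 | target

Total step count: 6. Longest linear sequence: 6 steps (1 to 14).

Steps most likely to fail

Step 6 (labelled step). Ring closure of the ketene may lose out to bimolecular ketene dimerisation. The excited diazoketone may also lose nitrogen without migration and add as a carbene to the tethered enol ether. Cleavage of the C2–O1 bond in the zwitterion, followed by re-closure, would erode the configuration. The fallback uses known chemistry, sets out from 12 and returns at 14. Irradiation of 12 in THF in the presence of N,O-dimethylhydroxylamine lets the amine capture the ketene (amide variant of the Arndt–Eistert homologation) and should give (3R,17Z)-N-methoxy-N-methyl-3-(prop-1-en-2-yloxy)hexacos-17-enamide F1. CH3C≡CMgBr in THF at 0 °C should convert it into (6R,20Z)-6-(prop-1-en-2-yloxy)nonacos-20-en-2-yn-4-one F2. PPTS in wet MeOH should hydrolyse the enol ether to (6R,20Z)-6-hydroxynonacos-20-en-2-yn-4-one F3. Ph3PAuCl/AgOTf (catalytic) in CH2Cl2 should then close the ring by 6-endo-dig oxa-Michael addition to 14. C2–C3 still arises by the stereoretentive 1,2-shift; C4–C5 then comes from the acetylide addition.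

Step 3. The mixed ketal may ionise on the wrong oxygen, which returns the substrate as its silyl ether. Silylation of the ester to a silyl ketene acetal would cost the configuration at C2. The fallback sets out from 5 and returns at 8. It replaces ketalisation–elimination by iridium-catalysed transfer of the isopropenyl group from an enol ester: [Ir(cod)Cl]2 (2 mol %), Na2CO3, isopropenyl acetate, toluene, 100 °C. No silyl triflate and no oxocarbenium ion are involved, and the detour passes through no compound of its own (none F0).

Step 5. Acylation of the weakly nucleophilic silyl diazomethane by the mixed anhydride may be slow. Attack at the carbonate carbonyl, or acid-triggered loss of the enol ether during activation, may compete. The fallback sets out from 8 and returns at 12 without any carboxyl activation. Me(MeO)NMgCl (preformed from MeNHOMe·HCl and iPrMgCl, THF, –20 °C) should give (2R,16Z)-N-methoxy-N-methyl-2-(prop-1-en-2-yloxy)pentacos-16-enamide F4. MeMgBr should give the methyl ketone (3R,17Z)-3-(prop-1-en-2-yloxy)hexacos-17-en-2-one F5. Kinetic enolisation at the methyl group with LiN(SiMe3)2 at –78 °C and trapping with CF3CO2CH2CF3 should give (5R,19Z)-1,1,1-trifluoro-5-(prop-1-en-2-yloxy)octacos-19-ene-2,4-dione F6. Detrifluoroacetylative diazo transfer (MsN3, Et3N, H2O, MeCN) should then give 12.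

Further compounds
F0 | step 3 | none | none
F1 | step 6 | (3R,17Z)-N-methoxy-N-methyl-3-(prop-1-en-2-yloxy)hexacos-17-enamide | CCCCCCCC/C=C\CCCCCCCCCCCCC[C@@H](OC(C)=C)CC(=O)N(C)OC
F2 | step 6 | (6R,20Z)-6-(prop-1-en-2-yloxy)nonacos-20-en-2-yn-4-one | CCCCCCCC/C=C\CCCCCCCCCCCCC[C@@H](OC(C)=C)CC(=O)C#CC
F3 | step 6 | (6R,20Z)-6-hydroxynonacos-20-en-2-yn-4-one | CCCCCCCC/C=C\CCCCCCCCCCCCC[C@@H](O)CC(=O)C#CC
F4 | step 5 | (2R,16Z)-N-methoxy-N-methyl-2-(prop-1-en-2-yloxy)pentacos-16-enamide | CCCCCCCC/C=C\CCCCCCCCCCCCC[C@@H](OC(C)=C)C(=O)N(C)OC
F5 | step 5 | (3R,17Z)-3-(prop-1-en-2-yloxy)hexacos-17-en-2-one | CCCCCCCC/C=C\CCCCCCCCCCCCC[C@@H](OC(C)=C)C(C)=O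
F6 | step 5 | (5R,19Z)-1,1,1-trifluoro-5-(prop-1-en-2-yloxy)octacos-19-ene-2,4-dione | CCCCCCCC/C=C\CCCCCCCCCCCCC[C@@H](OC(C)=C)C(=O)CC(=O)C(F)(F)F
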